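The target is a 1,1,2-triarylethane whose single stereocentre C1 carries ring A, ring B and the C2 methylene of ring C. Because the phenol oxygen of ring B sits ortho to C1, the sequence O–C2–C1 can be tied into a five-membered ring, so the C1–C2 bond is disconnected to a ring B aryl ether of the ring C benzyl alcohol bearing a diaryl carbene at C1. One rhodium-catalysed insertion of this carbene into the O–CH2 hydrogen forms C1–C2, closes a 2,3-dihydrobenzofuran and fixes C1. The precursor is a bromo-substituted diaryldiazomethane with triisopropylsilyl-masked phenols; the C2–O bond is afterwards cut by ionic hydrogenation, and the stilbene is added by Heck coupling.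

Key step: step 9

Assumption: Rh2(S-PTAD)4 is taken to deliver the (3S) configuration of the dihydrobenzofuran; should the first run show the opposite sense, Rh2(R-PTAD)4 replaces it with no other change.

Remark: rings A and C carry triisopropylsilyl ethers because aryl tert-butyldimethylsilyl ethers would be at risk in hot hydrazine and under carbonate alkylation. Ring C is attached as its benzyl alcohol under Mitsunobu conditions because a 2,4-disilyloxybenzyl halide would ionise too readily to handle.

Step 1
Reactants: 1 2,4-dihydroxybenzaldehyde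
Product: 2 2,4-bis(triisopropylsilyloxy)benzaldehyde
Conditions: TIPSCl (2.4 equiv), imidazole (5 equiv), DMF, 0 °C to 40 °C
Reagents that add atoms: triisopropylsilyl chloride, CC(C)[Si](Cl)(C(C)C)C(C)C
Why: Imidazole-mediated O-silylation of both phenols (silyl ether formation), with warming and excess reagent to overcome the hydrogen-bonded ortho hydroxyl; triisopropylsilyl aryl ethers should survive the Grignard, hydrazine and acid steps and still leave with fluoride.

Step 2
Reactants: 2 2,4-bis(triisopropylsilyloxy)benzaldehyde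
Product: 3 [2,4-bis(triisopropylsilyloxy)phenyl]methanol
Conditions: NaBH4, THF/MeOH, 0 °C; aqueous work-up
Reagents that add atoms: none
Why: Borohydride reduction of the aldehyde to the benzylic alcohol; the bulky silyl group and the cold protic medium should suppress migration of the ortho silyl group to the new alkoxide.

Step 3
Reactants: 3 [2,4-bis(triisopropylsilyloxy)phenyl]methanol; 4 5-bromo-2-hydroxy-3-methoxybenzaldehyde
Product: 5 2-{[2,4-bis(triisopropylsilyloxy)phenyl]methoxy}-5-bromo-3-methoxybenzaldehyde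
Conditions: PPh3, DIAD, THF, 0 °C to rt
Reagents that add atoms: none
Why: Mitsunobu etherification, in which the acidic, aldehyde-activated phenol of 4 is a good pronucleophile for the activated benzylic alcohol; the neutral medium spares the aryl silyl ethers.

Step 4
Reactants: 6 4-bromo-2-methoxyphenol
Product: 7 (4-bromo-2-methoxyphenoxy)triisopropylsilane
Conditions: TIPSCl, imidazole, DMF, rt
Reagents that add atoms: triisopropylsilyl chloride, CC(C)[Si](Cl)(C(C)C)C(C)C
Why: Standard imidazole-mediated phenol silylation, which masks the acidic OH before the organomagnesium step.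

Step 5
Reactants: 7 (4-bromo-2-methoxyphenoxy)triisopropylsilane; 5 2-{[2,4-bis(triisopropylsilyloxy)phenyl]methoxy}-5-bromo-3-methoxybenzaldehyde
Product: 9 rac-(2-{[2,4-bis(triisopropylsilyloxy)phenyl]methoxy}-5-bromo-3-methoxyphenyl)[3-methoxy-4-(triisopropylsilyloxy)phenyl]methanol, via arylmagnesium bromide 8 (not isolated)
Conditions: Mg turnings, I2 (cat.), THF, reflux; then 5, THF, −20 °C to 0 °C; H2O, sat. aq NH4Cl
Reagents that add atoms: none
Why: Grignard formation from the electron-rich aryl bromide and 1,2-addition to the aldehyde; at low temperature the aryl bromide of 5 should not exchange with the arylmagnesium reagent, and the carbinol centre may be racemic because step 6 removes it.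

Step 6
Reactants: 9 rac-(2-{[2,4-bis(triisopropylsilyloxy)phenyl]methoxy}-5-bromo-3-methoxyphenyl)[3-methoxy-4-(triisopropylsilyloxy)phenyl]methanol
Product: 10 (2-{[2,4-bis(triisopropylsilyloxy)phenyl]methoxy}-5-bromo-3-methoxyphenyl)[3-methoxy-4-(triisopropylsilyloxy)phenyl]methanone
Conditions: Dess–Martin periodinane, NaHCO3, CH2Cl2, 0 °C to rt
Reagents that add atoms: none
Why: Dess–Martin oxidation of a doubly benzylic secondary alcohol to the benzophenone; bicarbonate buffering protects the acid-sensitive electron-rich benzylic ether and the silyl ethers.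

Step 7
Reactants: 10 (2-{[2,4-bis(triisopropylsilyloxy)phenyl]methoxy}-5-bromo-3-methoxyphenyl)[3-methoxy-4-(triisopropylsilyloxy)phenyl]methanone
Product: 11 hydrazone of ketone 10 (mixture of C=N isomers)
Conditions: N2H4·H2O (excess), AcOH (cat.), EtOH, 80 °C
Reagents that add atoms: hydrazine (as monohydrate), NN
Why: Condensation of the diaryl ketone with excess hydrazine under acetate buffering (hydrazone formation); the excess suppresses azine formation and the triisopropylsilyl ethers should tolerate the mildly basic hot medium.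

Step 8
Reactants: 11 hydrazone of ketone 10
Product: 12 2-{[2,4-bis(triisopropylsilyloxy)phenyl]methoxy}-5-bromo-1-{diazo[3-methoxy-4-(triisopropylsilyloxy)phenyl]methyl}-3-methoxybenzene
Conditions: activated MnO2 (10 equiv), CH2Cl2, 0 °C, dark; filtration through Celite, concentration in the cold, used at once
Reagents that add atoms: none
Why: Dehydrogenation of an N-unsubstituted hydrazone by MnO2, the standard route to diphenyldiazomethane-type compounds, under neutral conditions that touch no other group.

Step 9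
Reactants: 12 2-{[2,4-bis(triisopropylsilyloxy)phenyl]methoxy}-5-bromo-1-{diazo[3-methoxy-4-(triisopropylsilyloxy)phenyl]methyl}-3-methoxybenzene
Product: 13 (2R,3S)-2-[2,4-bis(triisopropylsilyloxy)phenyl]-5-bromo-7-methoxy-3-[3-methoxy-4-(triisopropylsilyloxy)phenyl]-2,3-dihydro-1-benzofuran (cis)
Conditions: Rh2(S-PTAD)4 (tetrakis[(S)-(1-adamantyl)(N-phthalimido)acetato]dirhodium, 1 mol%), CH2Cl2, 4 Å MS, 0 °C, slow addition of 12
Reagents that add atoms: none
Why: Rh2(S-PTAD)4, a dimer of divalent rhodium, adds to the diazo carbon of 12 and expels N2 to give a rhodium-bound diaryl carbene at C1, which takes up the hydridic O–CH2 hydrogen of the ring C benzyl ether while the C1–C2 bond forms in an asynchronous, hydride-transfer-like insertion. The closest known reaction type is the enantioselective dirhodium-catalysed intramolecular C–H insertion of donor/donor diaryl carbenes into benzylic ethers, which gives cis-2,3-diaryl-2,3-dihydrobenzofurans. The ring closes by 1,5-insertion, so that the carbene carbon, C3a, C7a, O1 and C2 become the five-membered dihydrofuran ring fused to ring B. C3 (C1 of the target) is set by the chiral phthalimido-adamantylacetate pocket of the catalyst, which shields one face of the carbene; C2 is expected cis from the compact transition state, but its configuration is irrelevant because step 10 turns it into CH2. The step needs enantiofacial control at C1 and chemoselectivity for the single ether C–H over azine or alkene formation. These are secured by the low electrophilicity of a carbene flanked by two electron-rich aryl groups, by activation of the target C–H through oxygen and the 2,4-disilyloxyphenyl ring, by both methoxy groups being meta to C1 and out of reach, and by slow addition of 12 to the catalyst.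

Step 10
Reactants: 13 (2R,3S)-2-[2,4-bis(triisopropylsilyloxy)phenyl]-5-bromo-7-methoxy-3-[3-methoxy-4-(triisopropylsilyloxy)phenyl]-2,3-dihydro-1-benzofuran
Product: 14 2-{(1S)-2-[2,4-bis(triisopropylsilyloxy)phenyl]-1-[3-methoxy-4-(triisopropylsilyloxy)phenyl]ethyl}-4-bromo-6-methoxyphenol
Conditions: Et3SiH (10 equiv), CF3CO2H (5 equiv), CH2Cl2, −20 °C to 0 °C
Reagents that add atoms: none
Why: Ionic hydrogenation, as in silane-scavenged acidolysis of 2,4-dialkoxybenzyl ethers: protonation of the ring oxygen releases the ring B phenol and a C2 cation stabilised by the ortho and para silyloxy groups of ring C, which the silane reduces to CH2; C1 is not a reacting centre and should keep its S configuration.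

Step 11
Reactants: 15 3,5-dihydroxybenzaldehyde
Product: 16 3,5-bis(tert-butyldimethylsilyloxy)benzaldehyde
Conditions: TBSCl (2.4 equiv), imidazole, DMF, rt
Reagents that add atoms: tert-butyldimethylsilyl chloride, CC(C)(C)[Si](C)(C)Cl
Why: Standard phenol silylation; tert-butyldimethylsilyl is sufficient here because ring D only has to pass the Wittig and Heck steps.

Step 12
Reactants: 16 3,5-bis(tert-butyldimethylsilyloxy)benzaldehyde
Product: 17 1-ethenyl-3,5-bis(tert-butyldimethylsilyloxy)benzene (ring D styrene)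
Conditions: Ph3PCH3Br, KOt-Bu, THF, 0 °C to rt
Reagents that add atoms: methyltriphenylphosphonium bromide, C[P+](c1ccccc1)(c1ccccc1)c1ccccc1.[Br-]
Why: Wittig methylenation of an aromatic aldehyde with the non-stabilised ylide, pre-formed so that no free alkoxide attacks the aryl silyl ethers.

Step 13
Reactants: 14 2-{(1S)-2-[2,4-bis(triisopropylsilyloxy)phenyl]-1-[3-methoxy-4-(triisopropylsilyloxy)phenyl]ethyl}-4-bromo-6-methoxyphenol; 17 1-ethenyl-3,5-bis(tert-butyldimethylsilyloxy)benzene
Product: 18 2-{(1S)-2-[2,4-bis(triisopropylsilyloxy)phenyl]-1-[3-methoxy-4-(triisopropylsilyloxy)phenyl]ethyl}-4-{(E)-2-[3,5-bis(tert-butyldimethylsilyloxy)phenyl]ethenyl}-6-methoxyphenol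
Conditions: Pd(OAc)2 (5 mol%), P(o-tol)3 (15 mol%), Et3N, DMF, 100 °C
Reagents that add atoms: none
Why: Mizoroki–Heck reaction: oxidative addition of zerovalent palladium into the aryl bromide, syn insertion of the styrene at its terminal carbon and syn beta-hydride elimination should give the E-stilbene; free bromophenols are competent partners under phosphine/amine conditions and the C1 stereocentre is remote from the reacting site.

Step 14
Reactants: 18 2-{(1S)-2-[2,4-bis(triisopropylsilyloxy)phenyl]-1-[3-methoxy-4-(triisopropylsilyloxy)phenyl]ethyl}-4-{(E)-2-[3,5-bis(tert-butyldimethylsilyloxy)phenyl]ethenyl}-6-methoxyphenol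
Product: 19 5-[(E)-2-{3-[(1S)-2-(2,4-dihydroxyphenyl)-1-(4-hydroxy-3-methoxyphenyl)ethyl]-4-hydroxy-5-methoxyphenyl}ethenyl]benzene-1,3-diol (CNP0254096.1)
Conditions: TBAF (6 equiv), AcOH (6 equiv), degassed THF, 0 °C to rt
Reagents that add atoms: none
Why: Fluoride-driven cleavage of all five aryl silyl ethers (three triisopropylsilyl, two tert-butyldimethylsilyl) through Si–F bond formation; acetic acid buffering keeps the air-sensitive polyphenol protonated, and the E-alkene, the methyl ethers and C1 are untouched.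

Compound list
1 | 2,4-dihydroxybenzaldehyde | O=Cc1ccc(O)cc1O | starting material
2 | 2,4-bis(triisopropylsilyloxy)benzaldehyde | O=Cc1ccc(O[Si](C(C)C)(C(C)C)C(C)C)cc1O[Si](C(C)C)(C(C)C)C(C)C | intermediate
3 | [2,4-bis(triisopropylsilyloxy)phenyl]methanol | OCc1ccc(O[Si](C(C)C)(C(C)C)C(C)C)cc1O[Si](C(C)C)(C(C)C)C(C)C | intermediate
4 | 5-bromo-2-hydroxy-3-methoxybenzaldehyde | COc1cc(Br)cc(C=O)c1O | starting material
5 | 2-{[2,4-bis(triisopropylsilyloxy)phenyl]methoxy}-5-bromo-3-methoxybenzaldehyde | COc1cc(Br)cc(C=O)c1OCc1ccc(O[Si](C(C)C)(C(C)C)C(C)C)cc1O[Si](C(C)C)(C(C)C)C(C)C | intermediate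
6 | 4-bromo-2-methoxyphenol | COc1cc(Br)ccc1O | starting material
7 | (4-bromo-2-methoxyphenoxy)triisopropylsilane | COc1cc(Br)ccc1O[Si](C(C)C)(C(C)C)C(C)C | intermediate
8 | [3-methoxy-4-(triisopropylsilyloxy)phenyl]magnesium bromide | COc1cc([Mg]Br)ccc1O[Si](C(C)C)(C(C)C)C(C)C | intermediate
9 | rac-(2-{[2,4-bis(triisopropylsilyloxy)phenyl]methoxy}-5-bromo-3-methoxyphenyl)[3-methoxy-4-(triisopropylsilyloxy)phenyl]methanol | COc1cc(C(O)c2cc(Br)cc(OC)c2OCc2ccc(O[Si](C(C)C)(C(C)C)C(C)C)cc2O[Si](C(C)C)(C(C)C)C(C)C)ccc1O[Si](C(C)C)(C(C)C)C(C)C | intermediate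
10 | (2-{[2,4-bis(triisopropylsilyloxy)phenyl]methoxy}-5-bromo-3-methoxyphenyl)[3-methoxy-4-(triisopropylsilyloxy)phenyl]methanone | COc1cc(C(=O)c2cc(Br)cc(OC)c2OCc2ccc(O[Si](C(C)C)(C(C)C)C(C)C)cc2O[Si](C(C)C)(C(C)C)C(C)C)ccc1O[Si](C(C)C)(C(C)C)C(C)C | intermediate
11 | hydrazone of ketone 10 (mixture of C=N isomers) | COc1cc(C(=NN)c2cc(Br)cc(OC)c2OCc2ccc(O[Si](C(C)C)(C(C)C)C(C)C)cc2O[Si](C(C)C)(C(C)C)C(C)C)ccc1O[Si](C(C)C)(C(C)C)C(C)C | intermediate
12 | 2-{[2,4-bis(triisopropylsilyloxy)phenyl]methoxy}-5-bromo-1-{diazo[3-methoxy-4-(triisopropylsilyloxy)phenyl]methyl}-3-methoxybenzene | COc1cc(C(=[N+]=[N-])c2cc(Br)cc(OC)c2OCc2ccc(O[Si](C(C)C)(C(C)C)C(C)C)cc2O[Si](C(C)C)(C(C)C)C(C)C)ccc1O[Si](C(C)C)(C(C)C)C(C)C | intermediate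
13 | (2R,3S)-2-[2,4-bis(triisopropylsilyloxy)phenyl]-5-bromo-7-methoxy-3-[3-methoxy-4-(triisopropylsilyloxy)phenyl]-2,3-dihydro-1-benzofuran (cis) | COc1cc([C@@H]2[C@H](c3ccc(O[Si](C(C)C)(C(C)C)C(C)C)cc3O[Si](C(C)C)(C(C)C)C(C)C)Oc3c(OC)cc(Br)cc32)ccc1O[Si](C(C)C)(C(C)C)C(C)C | intermediate
14 | 2-{(1S)-2-[2,4-bis(triisopropylsilyloxy)phenyl]-1-[3-methoxy-4-(triisopropylsilyloxy)phenyl]ethyl}-4-bromo-6-methoxyphenol | COc1cc([C@H](Cc2ccc(O[Si](C(C)C)(C(C)C)C(C)C)cc2O[Si](C(C)C)(C(C)C)C(C)C)c2cc(Br)cc(OC)c2O)ccc1O[Si](C(C)C)(C(C)C)C(C)C | intermediate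
15 | 3,5-dihydroxybenzaldehyde | O=Cc1cc(O)cc(O)c1 | starting material
16 | 3,5-bis(tert-butyldimethylsilyloxy)benzaldehyde | O=Cc1cc(O[Si](C)(C)C(C)(C)C)cc(O[Si](C)(C)C(C)(C)C)c1 | intermediate
17 | 1-ethenyl-3,5-bis(tert-butyldimethylsilyloxy)benzene | C=Cc1cc(O[Si](C)(C)C(C)(C)C)cc(O[Si](C)(C)C(C)(C)C)c1 | intermediate
18 | 2-{(1S)-2-[2,4-bis(triisopropylsilyloxy)phenyl]-1-[3-methoxy-4-(triisopropylsilyloxy)phenyl]ethyl}-4-{(E)-2-[3,5-bis(tert-butyldimethylsilyloxy)phenyl]ethenyl}-6-methoxyphenol | COc1cc([C@H](Cc2ccc(O[Si](C(C)C)(C(C)C)C(C)C)cc2O[Si](C(C)C)(C(C)C)C(C)C)c2cc(/C=C/c3cc(O[Si](C)(C)C(C)(C)C)cc(O[Si](C)(C)C(C)(C)C)c3)cc(OC)c2O)ccc1O[Si](C(C)C)(C(C)C)C(C)C | intermediate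
19 | 5-[(E)-2-{3-[(1S)-2-(2,4-dihydroxyphenyl)-1-(4-hydroxy-3-methoxyphenyl)ethyl]-4-hydroxy-5-methoxyphenyl}ethenyl]benzene-1,3-diol (CNP0254096.1) | COc1cc([C@H](Cc2ccc(O)cc2O)c2cc(/C=C/c3cc(O)cc(O)c3)cc(OC)c2O)ccc1O | target

Total step count: 14. Longest linear sequence: 11 steps (steps 1, 2, 3, 5, 6, 7, 8, 9, 10, 13, 14).

Steps most likely to fail

1. Step 9. The bulky ortho silyloxy group on the carbon that undergoes insertion, together with the strongly hydridic character of that C–H bond, may loosen the transition state towards a stepwise hydride transfer, so that ring closure occurs on both faces of C1 and enantiomeric purity is lost. The fallback replaces catalyst control by classical resolution. It sets out from 14 of insufficient enantiomeric purity, whose ring B phenol is acylated with (1S)-camphanic chloride (Et3N, DMAP, CH2Cl2). The diastereomeric esters are separated by chromatography or crystallisation to give the camphanate ester of (S)-14 F1, and brief methanolysis (K2CO3, MeOH/THF, 0 °C) cleaves the aryl ester far faster than the triisopropylsilyl ethers. The fallback comes back to the route at 14.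

2. Step 10. The C2 cation may lose the neighbouring doubly benzylic C1 proton faster than it takes hydride, and re-protonation and reduction of the resulting triarylethylene would erode the configuration at C1; partial loss of silyl groups in acid is a second concern. The fallback avoids a cation altogether and sets out from 13. Miyaura borylation (B2pin2, Pd(dppf)Cl2, KOAc, dioxane, 80 °C) exchanges bromine for boron to give the dihydrobenzofuran pinacol boronate F2. Neutral hydrogenolysis of the benzyl aryl ether (H2, Pd(OH)2 on carbon, EtOAc/EtOH, rt), which the boronate and silyl ethers tolerate, opens the ring to the phenol pinacol boronate F3. Suzuki–Miyaura coupling (Pd(dppf)Cl2, K3PO4, THF/H2O, 40 °C) with the ring D (E)-vinyl iodide F4, made from 16 by Takai olefination (CrCl2, CHI3, THF), then gives the stilbene. The fallback comes back to the route at 18.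

3. Step 13. Oxidative addition into a bromide para to a phenol that is partly deprotonated by the amine may be slow, so that arylation at the internal styrene carbon and thermal desilylation compete. The fallback changes the coupling type and sets out from 14. Styrene 17 is converted by cross-metathesis with vinylboronic acid pinacol ester (second-generation Grubbs catalyst, CH2Cl2, 40 °C) into the ring D (E)-styryl pinacol boronate F5. F5 is joined to 14 by Suzuki–Miyaura coupling (Pd(OAc)2, SPhos, K3PO4, THF/H2O, 50 °C), which runs at lower temperature and fixes the regiochemistry and E geometry in the boron reagent. The fallback comes back to the route at 18.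

Further compounds
F1 | step 9 | (1S,4R)-camphanate ester of the ring B phenol of 14 | COc1cc([C@H](Cc2ccc(O[Si](C(C)C)(C(C)C)C(C)C)cc2O[Si](C(C)C)(C(C)C)C(C)C)c2cc(Br)cc(OC)c2OC(=O)[C@@]34CC[C@@](C)(C(=O)O3)C4(C)C)ccc1O[Si](C(C)C)(C(C)C)C(C)C
F2 | step 10 | (2R,3S)-2-[2,4-bis(triisopropylsilyloxy)phenyl]-7-methoxy-3-[3-methoxy-4-(triisopropylsilyloxy)phenyl]-5-(4,4,5,5-tetramethyl-1,3,2-dioxaborolan-2-yl)-2,3-dihydro-1-benzofuran | COc1cc([C@@H]2[C@H](c3ccc(O[Si](C(C)C)(C(C)C)C(C)C)cc3O[Si](C(C)C)(C(C)C)C(C)C)Oc3c(OC)cc(B4OC(C)(C)C(C)(C)O4)cc32)ccc1O[Si](C(C)C)(C(C)C)C(C)C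
F3 | step 10 | 2-{(1S)-2-[2,4-bis(triisopropylsilyloxy)phenyl]-1-[3-methoxy-4-(triisopropylsilyloxy)phenyl]ethyl}-6-methoxy-4-(4,4,5,5-tetramethyl-1,3,2-dioxaborolan-2-yl)phenol | COc1cc([C@H](Cc2ccc(O[Si](C(C)C)(C(C)C)C(C)C)cc2O[Si](C(C)C)(C(C)C)C(C)C)c2cc(B3OC(C)(C)C(C)(C)O3)cc(OC)c2O)ccc1O[Si](C(C)C)(C(C)C)C(C)C
F4 | step 10 | 1-[(E)-2-iodoethenyl]-3,5-bis(tert-butyldimethylsilyloxy)benzene | I/C=C/c1cc(O[Si](C)(C)C(C)(C)C)cc(O[Si](C)(C)C(C)(C)C)c1
F5 | step 13 | 2-{(E)-2-[3,5-bis(tert-butyldimethylsilyloxy)phenyl]ethenyl}-4,4,5,5-tetramethyl-1,3,2-dioxaborolane | CC1(C)OB(/C=C/c2cc(O[Si](C)(C)C(C)(C)C)cc(O[Si](C)(C)C(C)(C)C)c2)OC1(C)C
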